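The numbers are assumed; the result is computed.

Temperature is what separates the flasks of this plate, and in each one substrate opens by separate reversible steps onto target, isomer of the product, third isomer and dormant form.

| flask | substrate | temperature | time |
|---|---|---|---|
| amber | 1.0 mM | 0 °C | 30 s |
| red | 1.0 mM | −20 °C | 30 s |
| ochre | 1.0 mM | 40 °C | 30 s |
| grey | 1.0 mM | 20 °C | 30 s |

    substrate ⇌ target (K1 = 1.1, k1 = 3.9 /s, Ea1 = 64.0 kJ/mol, ΔH1 = −90.0 kJ/mol)
    substrate ⇌ isomer of the product (K2 = 2.3, k2 = 0.082 /s, Ea2 = 69.0 kJ/mol, ΔH2 = 7.00 kJ/mol)
    substrate ⇌ third isomer (K3 = 0.33, k3 = 0.72 /s, Ea3 = 72.0 kJ/mol, ΔH3 = −43.0 kJ/mol)
    substrate ⇌ dormant form (K4 = 2.6, k4 = 1.1 /s, Ea4 = 63.0 kJ/mol, ΔH4 = −60.0 kJ/mol)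
    (constants at 0 °C)

- at 0 °C the constants are as listed, elsewhere as the activation energies and enthalpies make them

1. the flask that comes out highest in amount of target, in percent of the substrate charged, or "all alike" when all lie within 1.5 percentage points (amber / red / ochre / grey / all alike)
2. target at the end, in percent of the substrate charged, amber
3. target at the end, in percent of the substrate charged, red
4. target at the end, in percent of the substrate charged, ochre
5. target at the end, in percent of the substrate charged, grey

What looks wrong shows in the ochre flask, at 40 °C. The step to target has the largest rate constant at 0 °C and speeds up by a factor of 340 from the coldest flask to the hottest, and in ochre its forward constant is 143 /s, yet with an enthalpy of −90.0 kJ/mol its equilibrium constant there has fallen to 0.00697.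

We clear this up by asking how much time ochre allows. The step to the isomer of the product has the smallest rate constant at 0 °C, and still its relaxation half-life in ochre by this step alone, both ways together, 0.135 s, is far shorter than the 30 s allowed, so we reckon ochre as under thermodynamic control, with [target]/[substrate] equal to 0.00697. A first round sets target against substrate by themselves and gives 0.692 % of the charge as target, hardly any. But that answer leaves substrate as the whole remainder, while the other steps claim it too, with equilibrium constants in ochre of 3.41 for the isomer of the product, 0.0294 for the third isomer and 0.0890 for the dormant form, so we go round again with the charge shared out.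

One plus the sum of the equilibrium constants at the flask's temperature comes in ochre to 4.54, and we call it the dilution: the number by which the charge is divided to give substrate at equilibrium. Ochre's substrate is then 22.0 % of the charge and its target 0.154 %, the figure we commit to. The two numbers stop quarrelling: 143 /s belongs to the speed of the forward step, 0.00697 to the ratio at equilibrium. In amber the step to the isomer of the product has a forward constant of 0.082 /s, whose reciprocal 12.2 s lies below 30 s by too little for us to assume equilibrium, so we take our reckoning no further with amber or the colder red.

The forecast names red, with 16.3 % for amber, 66 % for red, 0.15 % for ochre and 1.66 % for grey, on the ground that “Grey and ochre reach full equilibrium within 30 s”.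

The simulation puts red highest, with 65.8 % in red, 16.3 % in amber, 1.66 % in grey and 0.154 % in ochre, where we had reckoned 0.154 %. Ochre's target reads 0.154 % at 15.0 s and 0.154 % at 300 s. The dilution of 4.54 also serves the ochre run with the conversion of substrate into isomer of the product struck out, both ways: removing 3.41 from it leaves 1.13, which puts target at 0.617 %, and that run gave 0.619 %.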